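Constants can wait: the first answers here come as fractions of the charge, straight from the readings.

| setting | dawn | spring | summer | dusk | winter |
|---|---|---|---|---|---|
| starting material | 0.0800 M | 0.0320 M | 0.160 M | 0.0800 M | 0.0800 M |
| partner | 0.160 M | 0.112 M | 0.160 M | 0.160 M | 0.160 M |
| free catalyst | 0.00240 M | 0.00240 M | 0.00240 M | 0.00360 M | 0.00240 M |
| time |  |  |  |  | 25 min |

| dawn run: time / min | dawn run: [target] / M | spring run: time / min | spring run: [target] / M | summer run: time / min | summer run: [target] / M | dusk run: time / min | dusk run: [target] / M |
|---|---|---|---|---|---|---|---|
| 0.33 | 0.0014 | 0.33 | 0.0011 | 0.33 | 0.0021 | 0.33 | 0.0013 |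
| 0.62 | 0.0027 | 0.62 | 4 × 10⁻⁴ | 0.62 | 0.0048 | 0.62 | 0.0024 |
| 1.2 | 0.0046 | 1.2 | 3 × 10⁻⁴ | 1.2 | 0.0092 | 1.2 | 0.0063 |
| 2.3 | 0.0084 | 2.3 | 0.0024 | 2.3 | 0.0155 | 2.3 | 0.0104 |
| 4.3 | 0.0129 | 4.3 | 0.0044 | 4.3 | 0.0242 | 4.3 | 0.0159 |
| 8.2 | 0.0165 | 8.2 | 0.0052 | 8.2 | 0.0304 | 8.2 | 0.0202 |

(standard deviation of a reading: 6 × 10⁻⁴ M)

1. how the opening rate goes with [free catalyst] round the charge of the dawn run: the exponent of the rate at two percent of starting material gone to target
2. how the opening rate goes with [partner] round the charge of the dawn run: the exponent of the rate at two percent of starting material gone to target
3. target in the winter run at 25 min, as a share of the starting material charged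
4. which of these the readings show (the substrate ties up the catalyst / nothing beyond the main steps / the catalyst wakes slowly / the product decays / the two partners rest in a complex)

- Overall: starting material + partner -> target, with free catalyst as catalyst.
- Constant volume, constant temperature.
- "The second partner" is partner.
- An order is taken over about fifteen percent of the charge, up and down.

**What does the dawn run give per minute at the opening?** Target at 1.2 min is 5.75% of the starting material charged. I take that early reading as the share turned, which gives 0.0479 min⁻¹.

**That rests on one noisy reading, and the partner falls too.** Yes. The scatter is 13.0% of that reading. The partner starts at twice the starting material, so calling the fall pseudo-first-order is a rough step. I accept it and work with the fraction left, exp(-rate × time).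

**What stands at 8.2 min in the dawn run?** The fraction left is 0.675, so 0.325 has turned, yet target reads 0.206. Target over the share turned is the kept share 0.635.

**Could an equilibrium give that level as well?** Reckoned the same way at that time, the summer run, with twice the starting material, keeps 0.585. The dusk run, with 1.50 times the catalyst, keeps 0.607. The kept share barely moves with these recipes, though the share turned differs, so I read it as target being lost with age.

**Then how fast is it lost?** If what has been made is on average half as old as the run, the dawn kept share gives a loss of 0.111 min⁻¹.

**And the winter run at 25 min?** The fraction left is 0.302, so 69.8% has turned. Formation and loss in sequence then give 18.2% as target.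

The forecast says 14%, lower than my figure, with exponents 0.5 in free catalyst and 1 in partner, and the choice: the product decays. It argues, among other things, “Equilibrium fits poorly because dusk exceeds dawn's plateau”.

The flask gives 0.59 for free catalyst, 1.1 for partner, 14.3% for the winter run, and the choice: the product decays.

    2 free catalyst ⇌ catalyst dimer, settled at all times (3350 M⁻¹)
    free catalyst + starting material + partner → target + free catalyst (690.0 M⁻² min⁻¹)
    target → decomposed product (0.1254 min⁻¹)

The winter figure is low because of the loss of target to decomposed product: the winter run with that step taken away holds 68.2% at 25 min against 14.3%, a difference of 54 percentage points. Set against that 68.2%, the target of the winter run with the loss taken away, the winter kept share is 0.210, lower than the 0.635 read in the dawn run at 8.2 min.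

The earlier runs and the new flask come from a simulation for substances that don't exist, noise included.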